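| setting | alpha | delta | beta | flask |
|---|---|---|---|---|
| left-handed substrate | 20 mM | 20 mM | 20 mM | 20 mM |
| right-handed substrate | 20 mM | 20 mM | 20 mM | 20 mM |
| reagent | 60 mM | 60 mM | 60 mM | 60.0 mM |
| free catalyst | 36 µM | 36 µM | 54 µM | 36 µM |
| racemization catalyst | 50 µM | 200 µM | 100 µM | 100 µM |
| remark | run made earlier | run made earlier | run made earlier |  |
| time |  |  |  | 8.0 h |

| run | time / h | left-handed product / % | right-handed product / % | left-handed substrate / % |
|---|---|---|---|---|
| alpha | 0.667 | 24 | 15 | 24 |
| alpha | 1.00 | 31 | 17 | 17 |
| alpha | 2.00 | 40 | 28 | 9 |
| alpha | 3.00 | 45 | 29 | 5 |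
| alpha | 5.00 | 43 | 36 | 2 |
| alpha | 8.00 | 50 | 41 | 2 |
| delta | 0.500 | 21 | 12 | 29 |
| delta | 1.50 | 38 | 22 | 14 |
| delta | 3.00 | 44 | 29 | 5 |
| delta | 4.00 | 47 | 33 | 7 |
| delta | 6.00 | 49 | 39 | 5 |
| delta | 8.00 | 48 | 38 | 3 |
| beta | 0.667 | 32 | 20 | 16 |
| beta | 1.33 | 44 | 31 | 9 |
| beta | 2.50 | 46 | 34 | 2 |
| beta | 4.00 | 49 | 41 | 1 |
| beta | 8.00 | 51 | 45 | 0 |

(scatter of a reading: 1.5 percentage points)

- free catalyst is single-handed; left-handed substrate and right-handed substrate are mirror images of each other, charged as a racemate, each of them at the stated concentration
- an excess is the difference of the two amounts in percent of their sum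
- an excess is below zero if the other one leads

- left-handed product and right-handed product together, in percent of the left-handed substrate and right-handed substrate charged together, at 8.0 h
- excess of left-handed product over right-handed product in the product at 8.0 h
- whether the exchange between left-handed substrate and right-handed substrate keeps pace with the reaction: how far the product's excess at 8.0 h gets from its value without exchange to its value with instant exchange (above 80% keeps pace, below 20% hardly takes part, else lags behind)

Each substrate is half of the charge, so left-handed and right-handed product show how much of each half has gone, provided no substrate crosses over. The logarithm of the unconverted left-handed half over the same logarithm for the right-handed half compares the two rates of loss; this is the selectivity factor s. Pooled over the first reading of each run, when crossing has had the least time, the readings give s = 1.94.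

Alpha and delta share the flask's free catalyst and hold 50 µM and 200 µM of racemization catalyst against its 100 µM. Their right-handed product at 8.00 h averages 39.5%. Through s, that amount goes with 47.6% of left-handed product without crossing, an excess of 9.29%. Instant exchange gives 32.1%. Delta reads an excess of 11.6% at 8.00 h, which is 10.2% of the way, under the 20% mark. The flask holds less racemization catalyst than delta, so this reckoning expects exchange to hardly take part, with an excess between 9.29% and 11.6%.

The forecast gives 89% of product together (85.5% to 92%), an excess of 10.5% (8.5% to 13%) and "hardly takes part", holding that “little right-handed substrate crosses over”. It reads 2.2 for the rate ratio where this reckoning reads 1.94.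

The flask gives 89.8% of product together and an excess of 10.5%, and its exchange hardly takes part, at 8.8% of the way.

    reagent + free catalyst + left-handed substrate → free catalyst + left-handed product (k = 180 M⁻² s⁻¹)
    reagent + free catalyst + right-handed substrate → free catalyst + right-handed product (k = 89.0 M⁻² s⁻¹)
    left-handed substrate + racemization catalyst ⇌ right-handed substrate + racemization catalyst, rate k3*[racemization catalyst]*[left-handed substrate] forward; the back reaction follows from the equilibrium constant (k = 0.160 M⁻¹ s⁻¹)
    2 racemization catalyst → spent catalyst (k = 0.790 M⁻¹ s⁻¹)
    2 reagent → homo dimer (k = 5.70 × 10⁻⁴ M⁻¹ s⁻¹)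

From the flask's 40.2% of right-handed product, s gives 47.9% of left-handed product; the flask holds 49.6%. A neighbour charged with 15 mM of reagent, the limiting reagent there, keeps 1.85% of it and ends with 12.6% of right-handed product. From that, s gives 21.5% of left-handed product, and the neighbour holds 22.4%. Its excess by s is 26.1%, and the simulated excess is 28.1%.

Readings and results are calculated for an exercise; scatter was added.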